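The readings were generated by integration with made-up constants, noise included.

Draw the product curve of the north-east flask before anything else; I did, from the four runs below, with a slope and a level.

| setting | east | north-west | west | south-west | north-east |
|---|---|---|---|---|---|
| starting material | 0.0500 M | 0.0300 M | 0.150 M | 0.0500 M | 0.360 M |
| partner | 0.0550 M | 0.0350 M | 0.0550 M | 0.170 M | 0.0550 M |
| free catalyst | 0.00500 M | 0.00500 M | 0.00500 M | 0.00500 M | 0.00500 M |
| time |  |  |  |  | 19 h |

- east run (time / h: [product] / M): 0.76: 4.6 × 10⁻⁴; 1.4: 0.00233; 2.8: 0.00607; 5.2: 0.01231; 10: 0.01975; 19: 0.02355
- north-west run (time / h: [product] / M): 0.76: 2.6 × 10⁻⁴; 1.4: 0.00115; 2.8: 0.00348; 5.2: 0.00734; 10: 0.01235; 19: 0.01470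
- west run (time / h: [product] / M): 0.76: 8.5 × 10⁻⁴; 1.4: 0.00185; 2.8: 0.00670; 5.2: 0.01321; 10: 0.02091; 19: 0.02364
- south-west run (time / h: [product] / M): 0.76: 0.00224; 1.4: 0.00650; 2.8: 0.01788; 5.2: 0.03593; 10: 0.04883; 19: 0.05006

(standard deviation of a reading: 2 × 10⁻⁴ M)

- Overall: starting material + partner -> product, with free catalyst as catalyst.
- Constant volume, constant temperature.
- Bound and free are read together.
- An order is taken over about fifteen percent of the charge, up and down.

- reaction order in [starting material] at the outset, round the charge of the east run, defined at two percent of the starting material turned into product (one fixed amount of product, the same in the runs compared)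
- reaction order in [partner] at the outset, round the charge of the east run, defined at two percent of the starting material turned into product
- product in the north-east run at 19 h, as a share of the starting material charged

The curve starts flat: at 0.76 h the west run held 8.5 × 10⁻⁴ M of product. Then it straightens. Between 2.8 h and 5.2 h the west run climbed 0.00271 M h⁻¹, and the east run, with 3.00 times less starting material, climbed 0.00260 M h⁻¹. The south-west run, with 3.09 times the partner of the east run, climbed 2.89 times as fast. So the slope followed the partner, and I gave the north-east flask the west slope.

Next came the level. At 19 h the west run still held 0.0314 M of partner and 0.126 M of starting material, yet it had nearly stopped, so I took the catalyst to be what ended. In that run ln(c(partner) charged / c(partner) left) came to 0.562. I called this the catalyst's budget: the pseudo-first-order lifetimes of partner that one charge of catalyst pays for. The east run gave 0.559 and the north-west run 0.545, from different charges.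

Spent on the north-east flask, the budget put the level at 0.0236 M. The straight slope meets that level at 8.72 h, and 19 h is twice that, so I placed the asked time on the level, at a share of 6.57%. The orders I left to the flask, since the two percent mark lies between the east readings at 0.76 h and 1.4 h, on the flat start.

The forecast gave 0.12 and 0.75 for the orders and 6.7% for the share, above mine, holding that "the catalyst dies with time, after a fixed integrated turnover".

The flask gave orders of 0.090 and 0.62 and a share of 6.67%.

    active catalyst + starting material ⇌ catalyst-substrate complex, settled at all times (105.0 M⁻¹)
    catalyst-substrate complex + partner → product + active catalyst + by-product (36.72 M⁻¹ h⁻¹)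
    catalyst-substrate complex → spent catalyst + starting material (0.3146 h⁻¹)
    free catalyst → active catalyst (0.3283 h⁻¹)

Read back through the same logarithm, that share is a budget of 0.574. The level comes from the loss of complex to spent catalyst: with that step removed, the north-east run reaches 14.4% instead of 6.67%. Each complex either turns over with partner or dies, so the constants of those two steps and the catalyst charge give a budget of 0.584. On the north-west charge my budget gives a level of 0.0150 M, about half of its starting material, and the north-west run comes to that half at 20.4 h.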